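## Analysis of the target

The target 16 is a flavanone: a chroman-4-one in which benzo ring A is fused to pyranone ring C, and C2 carries ring B, a 3,4-dimethoxyphenyl group. Ring A has no hydrogen left. C4a holds the ketone carbon C4, C5 to C7 hold methoxy groups, C8 holds the only free hydroxyl and C8a holds the ring oxygen O1. C2 is the only stereocentre; it is S-configured, benzylic and bound to O1, and there is no second centre to relate it to. It is fragile: once the C4 ketone can enolise, base or hot acid opens ring C by retro-oxa-Michael reaction to an achiral 2'-hydroxychalcone, and reclosure gives the racemate. Ring A is very electron-rich, and the 8-hydroxyl stands para to the 5-methoxy group, a hydroquinone monoether that oxidants turn into a quinone. The hard parts are to set C2 and keep it, to build a benzene ring with six substituents, and to tell four ring A oxygens apart so that only O8 ends free. The strategy rests on the neighbouring pair C4a/C8a: an acyl carbon and an ether oxygen on adjacent ring carbons are the two ends of an aryne triple bond, and the flanking groups at C5 and C8 can be chosen so that the two ends differ.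

## Retrosynthetic reasoning

**16 to 15 (C8–O to C8–B).** The free hydroxyl is traced back to the pinacol boronate 15. Boron is unlike the three methoxy groups, so no selective ether cleavage is needed. It is also the group that controls the ring-forming step. The forward reaction has to replace boron by oxygen at C8 without opening ring C.

**15 to 7 and 10 (O1–C8a and C4–C4a).** Both bonds sit on adjacent carbons of ring A, so cutting them together removes ring C and leaves two halves of similar size, triflate 7 (fragment 1) and hydroxy amide 10 (fragment 2). C2 lies outside both cuts and arrives complete in 10. In the forward direction 7 must give aryne 12 across C4a–C8a, alkoxide 11 must add its oxygen to C8a, and the arylmagnesium 13 left at C4a must close onto the amide to give 14 and then 15.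

- The acyl group is an N-methoxy-N-methyl amide because its adduct 14 stays tetrahedral until work-up. The ketone is then never exposed to base, and C2 cannot be lost through ring opening.
- C8 carries boron and not a protected oxygen. An alkoxy group at C8 would act like the C5 methoxy group and cancel its directing effect. Boron has the opposite preference, so both flanking groups send the oxygen to C8a.

**7 to 6, 2, 1 and 3 (O–S, C8–B, two C–I).** Triflate 7 comes from phenol 6. The boron of 6 comes from one iodine of the symmetric diiodophenol 2 by iodine–magnesium exchange and trapping with boric ester 3. This is done on the phenoxide, before the triflate exists, because a magnesium placed ortho to a triflate would expel it at once. The two iodines of 2 are equivalent, so the mono-exchange has no regiochemical question. 2 comes from phenol 1 by twofold iodination of its only two free positions. The hydroxyl carbon of 1 becomes C8a, its methoxy carbons become C5 to C7, and the two iodinated carbons become C4a and C8.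

**10 to 9 and 8 (amide C–N, carbinol C–H).** Amide 10 comes from ester 9 by aminolysis. The stereocentre of 9 comes from keto ester 8 by asymmetric hydrogenation, a reaction of known facial sense. The forward steps must set the S configuration and keep the β-hydroxy carbonyl unit from retro-aldol cleavage or dehydration.

## Alternatives that were turned down

**Alternative 1:** The cut is C3–C4, with C4 as a masked acyl anion. In the key step the aryl dithiane A2 is deprotonated with an alkyllithium base and the carbanion displaces the primary tosylate (6-exo-tet) to give the spiro dithioketal A1.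

- For: every reaction type is long established, the new bond is a plain alkylation, and C2 is a spectator. C4 stays a dithioketal, so ring opening cannot racemise C2 before the end. On certainty of the key step this plan is stronger than the chosen one.
- Against: A2 already contains the O1 ether between a hindered phenol and the electron-rich benzylic carbon. That ether has to be made by substitution with inversion, which tends to leak through the benzylic cation.
- Against: the dithiane carbon lies between two ortho oxygens, so its anion is hindered. C2–H is benzylic and next to oxygen; metalation there would give a cyclopropane by attack on the tosylate.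
- Against: O8 must be introduced and benzylated selectively early. After A1 two more steps follow: dithioketal cleavage with thiophilic or oxidising reagents, which three electron-rich rings tolerate poorly, and hydrogenolysis.
- Comparison: the line is roughly twice as long. The chosen strategy offers convergence, no substitution at the stereocentre and no protecting group in place of that certainty.

**Alternative 2:** The cut is C8–C8a, and with it the whole of ring A: C5 to C8 come from a squaric ester, C4a and C8a from the enol ether double bond of a dihydropyran. In the key step cyclobutenone A4 is heated in an aromatic solvent; four-electron ring opening gives a dienylketene, six-electron closure forms C8–C8a, and tautomerisation gives phenol A3.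

- For: the substitution pattern of ring A follows from connectivity, not from selectivity on an arene. O8 emerges free and the other three oxygens as methyl ethers, with no reagent. On telling the ring A oxygens apart it is stronger than the chosen plan, which needs a boron placeholder and a final oxidation.
- Against: A4 needs an enantioenriched, metalated dihydropyran with two stereocentres, its addition to a squaric ester and O-methylation of a hindered tertiary alkoxide.
- Against: C4 arrives as a silyl ether at the wrong oxidation level. After A3 come desilylation and oxidation of a benzylic alcohol next to a free hydroquinone monoether, which is oxidised more easily than the alcohol. Protecting the phenol costs two more steps.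
- Against: the allylic silyloxy group may be eliminated at the temperature of the thermolysis, and one stereocentre is built only to be destroyed.
- Comparison: about ten steps in the longest line against five. The chosen strategy buys ring A complete and has C4 at the ketone level as soon as ring C closes.

**Alternative 3:** The cut is C2–C3. In the key step diazoketone A6 is treated with a chiral dirhodium tetracarboxylate catalyst; the carbene inserts into the benzylic C–H bond next to O1, closes ring C and sets C2, giving A5.

- For: ring and stereocentre are made in one catalytic step from an achiral precursor, only a diatomic gas is lost, and no chiral building block is needed. On economy of the stereo-defining event it is stronger than the chosen plan.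
- Against: the carbene carbon sits five atoms from O1. Attack of O1 on the carbene gives a five-membered oxonium ylide, and a [1,2]-Stevens shift of the electron-rich benzyl group then leads to benzofuranone A7. This is the usual course for ortho-alkoxyaryl diazoketones, and insertion to a six-membered ring is the slower mode.
- Against: the methyl C–H bonds and the oxygen of the C5 methoxy group compete in the same way.
- Against: carbenes with only one acceptor group give the least reliable enantiocontrol, and the configuration would rest on the catalyst alone.
- Against: A6 still needs a hexasubstituted benzoic acid with O8 differentiated, and a final desilylation.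
- Comparison: the length is similar at best. The chosen strategy takes C2 from a hydrogenation of known sense, and its ring closure has no ylide pathway.

Key step: step 6

Assumption: the ruthenium catalyst with the (R)-configured BINAP ligand is taken to give the (S)-carbinol from an aryl β-keto ester, its usual sense; if the sense were the other one, the (S)-ligand would be used. Ring A atoms carry their chromanone numbers (C4a, C5 to C8, C8a) in every intermediate.

## Route

Step 1
Reactants: 1 3,4,5-trimethoxyphenol
Product: 2 2,6-diiodo-3,4,5-trimethoxyphenol
Conditions: NIS (2.2 equiv), MeCN, 0 °C to rt, dark; aq Na2S2O3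
Reagents that add atoms: N-iodosuccinimide, O=C1CCC(=O)N1I
Why: Electrophilic aromatic iodination. The only two free positions of 1 are equivalent, each ortho to the hydroxyl and ortho and para to methoxy groups, so two equivalents of NIS can only give 2.

Step 2
Reactants: 2 2,6-diiodo-3,4,5-trimethoxyphenol; 3 2-isopropoxy-4,4,5,5-tetramethyl-1,3,2-dioxaborolane
Product: 6 2-iodo-3,4,5-trimethoxy-6-(4,4,5,5-tetramethyl-1,3,2-dioxaborolan-2-yl)phenol, via magnesium phenoxide 4 (not isolated), via C-magnesiated phenoxide 5 (not isolated)
Conditions: MeMgCl (1.0 equiv), THF, −30 °C; i-PrMgCl·LiCl (1.1 equiv), −30 to 0 °C; 3 (1.5 equiv), 0 °C to rt; aq NH4Cl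
Reagents that add atoms: none
Why: Iodine–magnesium exchange on a magnesium phenoxide, then borylation of the arylmagnesium with a boric ester. MeMgCl first removes the O–H, the exchange takes place next to O–Mg and OMe, and the doubly metalated ring of 5 resists a second exchange, so one iodine stays. Boron goes in before the triflate because the same exchange ortho to a triflate would expel it.

Step 3
Reactants: 6 2-iodo-3,4,5-trimethoxy-6-(4,4,5,5-tetramethyl-1,3,2-dioxaborolan-2-yl)phenol
Product: 7 2-iodo-3,4,5-trimethoxy-6-(4,4,5,5-tetramethyl-1,3,2-dioxaborolan-2-yl)phenyl trifluoromethanesulfonate (fragment 1)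
Conditions: Tf2O (1.3 equiv), pyridine (3 equiv), CH2Cl2, −20 to 0 °C
Reagents that add atoms: trifluoromethanesulfonic anhydride, O=S(=O)(OS(=O)(=O)C(F)(F)F)C(F)(F)F
Why: O-Sulfonylation of a phenol with triflic anhydride and pyridine. The aryl iodide, the pinacol boronate and the methyl ethers do not react at this temperature; 7 then carries the leaving group at C8a and the exchangeable iodine at C4a.

Step 4
Reactants: 8 ethyl 3-(3,4-dimethoxyphenyl)-3-oxopropanoate
Product: 9 ethyl (3S)-3-(3,4-dimethoxyphenyl)-3-hydroxypropanoate
Conditions: H2 (50 bar), RuCl2[(R)-BINAP](dmf)n (1 mol %), EtOH, 50 °C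
Reagents that add atoms: none
Why: Noyori asymmetric hydrogenation of a β-keto ester. Ketone and ester oxygens chelate ruthenium and the (R)-configured diphosphine sets the new carbinol centre, which for an aryl ketone carries the S descriptor; the aryl ethers and the ester are not reduced.

Step 5
Reactants: 9 ethyl (3S)-3-(3,4-dimethoxyphenyl)-3-hydroxypropanoate
Product: 10 (3S)-3-(3,4-dimethoxyphenyl)-3-hydroxy-N-methoxy-N-methylpropanamide (fragment 2)
Conditions: MeNH(OMe)·HCl (2 equiv), i-PrMgCl (5 equiv), THF, −20 to 0 °C; aq NH4Cl
Reagents that add atoms: N,O-dimethylhydroxylamine hydrochloride, CNOC.Cl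
Why: Aminolysis of the ester by the chloromagnesium amide of N,O-dimethylhydroxylamine made in the flask (Weinreb amide formation). One further equivalent of i-PrMgCl covers the free hydroxyl, and its magnesium alkoxide should be stable at this temperature, so the stereocentre is not touched.

Step 6
Reactants: 7 2-iodo-3,4,5-trimethoxy-6-(4,4,5,5-tetramethyl-1,3,2-dioxaborolan-2-yl)phenyl trifluoromethanesulfonate; 10 (3S)-3-(3,4-dimethoxyphenyl)-3-hydroxy-N-methoxy-N-methylpropanamide
Product: 15 (2S)-2-(3,4-dimethoxyphenyl)-5,6,7-trimethoxy-8-(4,4,5,5-tetramethyl-1,3,2-dioxaborolan-2-yl)chroman-4-one, via magnesium alkoxide 11 (not isolated), via aryne 12 (not isolated), via arylmagnesium ether 13 (not isolated), via chelated tetrahedral adduct 14 (not isolated)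
Conditions: 10 (1.5 equiv), i-PrMgCl·LiCl (1.5 equiv), THF, −78 °C; 7 (1.0 equiv); i-PrMgCl·LiCl (1.1 equiv) added slowly, −78 to 0 °C; aq NH4Cl, 0 °C
Reagents that add atoms: none
Why: Proposed new method: after 10 is deprotonated to alkoxide 11, iodine–magnesium exchange at C4a of 7 gives an arylmagnesium ortho to the triflate, which leaves at −78 °C to form aryne 12 across C4a–C8a; the oxygen of 11 adds to C8a, and the C4a arylmagnesium 13 attacks the N-methoxy-N-methyl amide carbonyl to give the magnesium-chelated adduct 14, which releases ketone 15 only on the cold NH4Cl quench. The closest known reaction types are the aryne annulation of salicylates to xanthones (oxygen addition, then capture of the aryl anion by a tethered acyl group), the addition of magnesium thiolates and amides to arynes made from 2-iodoaryl sulfonates with trapping of the new arylmagnesium, and the ortho-selective addition of amines to 3-borylbenzynes generated with i-PrMgCl·LiCl; new here are an aliphatic magnesium alkoxide as nucleophile and a tethered Weinreb amide as acceptor. Ring C closes by 6-exo-trig attack of C4a on the amide carbonyl, after the O1–C8a bond has been made between the two fragments. No stereocentre is created: C2 is the carbinol carbon of 10 and no bond to it is made or broken, and because C4 stays tetrahedral in 14 the ketone cannot enolise under the basic conditions, so ring opening and racemisation are shut off until work-up. The selectivity needed is addition of oxygen to C8a and not to C4a: the C5 methoxy group stabilises negative charge at its neighbour C4a by induction and so steers the nucleophile to the far carbon C8a, while the electropositive boryl group at C8 disfavours charge at C8a, favours attack there and can hold the alkoxide as a borate beside that carbon, so both flanking groups point the same way. Chemoselectivity rests on rate: exchange at an iodide ortho to a triflate should be faster at −78 °C than addition of i-PrMgCl to the amide or to boron, and slow addition keeps the Grignard reagent from competing with 11 for the aryne.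

Step 7
Reactants: 15 (2S)-2-(3,4-dimethoxyphenyl)-5,6,7-trimethoxy-8-(4,4,5,5-tetramethyl-1,3,2-dioxaborolan-2-yl)chroman-4-one
Product: 16 (2S)-2-(3,4-dimethoxyphenyl)-8-hydroxy-5,6,7-trimethoxychroman-4-one (the target, CNP0179923.1)
Conditions: NaBO3·4H2O (3 equiv), THF/H2O 1:1, 0 °C to rt; aq NH4Cl
Reagents that add atoms: sodium perborate tetrahydrate NaBO3·4H2O, [Na+].[O-]OB=O.O.O.O.O
Why: Oxidation of an aryl–boron bond by perborate. The peroxo oxygen adds to boron, C8 shifts from boron to oxygen, and the borate ester is hydrolysed to the phenol, so oxygen ends exactly where boron was. A short reaction at low temperature and a buffered quench should keep the enolisable flavanone from opening.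

## Compound list

1 | 3,4,5-trimethoxyphenol | COc1cc(O)cc(OC)c1OC | starting material
2 | 2,6-diiodo-3,4,5-trimethoxyphenol | COc1c(OC)c(OC)c(I)c(O)c1I | intermediate
3 | 2-isopropoxy-4,4,5,5-tetramethyl-1,3,2-dioxaborolane | CC(C)OB1OC(C)(C)C(C)(C)O1 | starting material
4 | chloromagnesium 2,6-diiodo-3,4,5-trimethoxyphenolate | COc1c(OC)c(OC)c(I)c(O[Mg]Cl)c1I | intermediate
5 | chloromagnesium 2-(chloromagnesio)-6-iodo-3,4,5-trimethoxyphenolate | COc1c(OC)c(OC)c([Mg]Cl)c(O[Mg]Cl)c1I | intermediate
6 | 2-iodo-3,4,5-trimethoxy-6-(4,4,5,5-tetramethyl-1,3,2-dioxaborolan-2-yl)phenol | COc1c(OC)c(OC)c(B2OC(C)(C)C(C)(C)O2)c(O)c1I | intermediate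
7 | 2-iodo-3,4,5-trimethoxy-6-(4,4,5,5-tetramethyl-1,3,2-dioxaborolan-2-yl)phenyl trifluoromethanesulfonate (fragment 1) | COc1c(OC)c(OC)c(B2OC(C)(C)C(C)(C)O2)c(OS(=O)(=O)C(F)(F)F)c1I | intermediate
8 | ethyl 3-(3,4-dimethoxyphenyl)-3-oxopropanoate | CCOC(=O)CC(=O)c1ccc(OC)c(OC)c1 | starting material
9 | ethyl (3S)-3-(3,4-dimethoxyphenyl)-3-hydroxypropanoate | COc1ccc([C@@H](O)CC(=O)OCC)cc1OC | intermediate
10 | (3S)-3-(3,4-dimethoxyphenyl)-3-hydroxy-N-methoxy-N-methylpropanamide (fragment 2) | COc1ccc([C@@H](O)CC(=O)N(C)OC)cc1OC | intermediate
11 | chloromagnesium (1S)-1-(3,4-dimethoxyphenyl)-3-[methoxy(methyl)amino]-3-oxopropan-1-olate | COc1ccc([C@@H](O[Mg]Cl)CC(=O)N(C)OC)cc1OC | intermediate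
12 | 2-(2,3-didehydro-4,5,6-trimethoxyphenyl)-4,4,5,5-tetramethyl-1,3,2-dioxaborolane (ring A aryne, triple bond C4a–C8a) | COC1=C(OC)C(OC)=C(B2OC(C)(C)C(C)(C)O2)C#C1 | intermediate
13 | {2-[(1S)-1-(3,4-dimethoxyphenyl)-3-[methoxy(methyl)amino]-3-oxopropoxy]-4,5,6-trimethoxy-3-(4,4,5,5-tetramethyl-1,3,2-dioxaborolan-2-yl)phenyl}magnesium chloride | COc1ccc([C@@H](Oc2c([Mg]Cl)c(OC)c(OC)c(OC)c2B3OC(C)(C)C(C)(C)O3)CC(=O)N(C)OC)cc1OC | intermediate
14 | chloromagnesium (2S)-2-(3,4-dimethoxyphenyl)-5,6,7-trimethoxy-4-[methoxy(methyl)amino]-8-(4,4,5,5-tetramethyl-1,3,2-dioxaborolan-2-yl)chroman-4-olate (C4 not defined) | COc1ccc([C@@H]2CC(O[Mg]Cl)(N(C)OC)c3c(c(B4OC(C)(C)C(C)(C)O4)c(OC)c(OC)c3OC)O2)cc1OC | intermediate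
15 | (2S)-2-(3,4-dimethoxyphenyl)-5,6,7-trimethoxy-8-(4,4,5,5-tetramethyl-1,3,2-dioxaborolan-2-yl)chroman-4-one | COc1ccc([C@@H]2CC(=O)c3c(c(B4OC(C)(C)C(C)(C)O4)c(OC)c(OC)c3OC)O2)cc1OC | intermediate
16 | (2S)-2-(3,4-dimethoxyphenyl)-8-hydroxy-5,6,7-trimethoxychroman-4-one | COc1ccc([C@@H]2CC(=O)c3c(c(O)c(OC)c(OC)c3OC)O2)cc1OC | target

## Step count and least certain steps

Total step count: 7. Longest linear sequence: 5 steps (steps 1, 2, 3, 6 and 7); the second branch (steps 4 and 5) joins at step 6.

**Step 6 (key step, proposed new method).** The most likely failure is loss of the aryne to other nucleophiles before the alkoxide adds. A hindered secondary magnesium alkoxide is a weak nucleophile and may be tied up on boron, so the isopropyl Grignard reagent, halide or arylmagnesium 13 can compete. Two further risks are retro-aldol cleavage or dehydration of alkoxide 11 before it adds, and proton transfer from C3–H to C4a in 13 ahead of ring closure, followed by loss of the aryloxide.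

The fallback makes the two bonds one after the other with known reaction types. It sets out from 6 and 8 and comes back to the route at 13, and through 14 at 15. Keto ester 8 would be hydrogenated with RuCl2[(S)-BINAP](dmf)n to ethyl (3R)-3-(3,4-dimethoxyphenyl)-3-hydroxypropanoate F1 and converted as in step 5 into (3R)-3-(3,4-dimethoxyphenyl)-3-hydroxy-N-methoxy-N-methylpropanamide F2. Mitsunobu etherification of phenol 6 with F2 (PPh3, DIAD, toluene, 0 °C) would form the O1–C2 bond with inversion and give (3S)-3-(3,4-dimethoxyphenyl)-3-[2-iodo-3,4,5-trimethoxy-6-(4,4,5,5-tetramethyl-1,3,2-dioxaborolan-2-yl)phenoxy]-N-methoxy-N-methylpropanamide F3. Iodine–magnesium exchange on F3 with i-PrMgCl·LiCl at −40 °C gives arylmagnesium 13 directly; there is no leaving group ortho to magnesium, so no aryne forms. 13 then closes onto the amide as in the main route (Parham-type cyclisation). The weak point of this fallback is ionisation at the electron-rich benzylic carbon during the Mitsunobu step.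

**Step 2.** The exchange on the electron-rich, already anionic ring may be sluggish or may not stop cleanly after one iodine. The doubly ortho-oxygenated boronate may also lose boron by protonation on work-up.

The fallback sets out from 2 and comes back at 6. The phenol would be protected with MOMCl and i-Pr2NEt as 1,3-diiodo-4,5,6-trimethoxy-2-(methoxymethoxy)benzene F4. One iodine would be exchanged with i-PrMgCl·LiCl at −40 °C, now on a neutral ring with two coordinating ortho oxygens, and the arylmagnesium trapped with 3 to give 2-[3-iodo-4,5,6-trimethoxy-2-(methoxymethoxy)phenyl]-4,4,5,5-tetramethyl-1,3,2-dioxaborolane F5. The acetal would be removed with ZnBr2 and n-PrSH in CH2Cl2 at 0 °C to give 6.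

**Step 7.** The mildly basic peroxide medium may open ring C by retro-oxa-Michael reaction. That would racemise C2, and the opened form could be drained by Algar–Flynn–Oyamada-type oxidation. Loss of boron by protonation and over-oxidation of the hydroquinone monoether to a quinone are the other risks.

The fallback sets out from 15 and comes back at 16. It uses a different oxidant class in a water-free medium: anhydrous Me3NO in CH2Cl2 transfers oxygen to boron, and C8 migrates to give (2S)-2-(3,4-dimethoxyphenyl)-5,6,7-trimethoxy-8-[(4,4,5,5-tetramethyl-1,3,2-dioxaborolan-2-yl)oxy]chroman-4-one F6. No hydroxide or peroxide anion is present at any point. The O–B bond of F6 is cleaved on a pH 7 work-up.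

**Step 5.** The electron-rich benzylic magnesium aldolate may undergo retro-aldol cleavage or dehydration to the cinnamoyl compound during aminolysis, which would cost material or enantiopurity.

The fallback sets out from 9 and comes back at 10. The ester would be saponified with LiOH in THF/H2O at 0 °C to (3S)-3-(3,4-dimethoxyphenyl)-3-hydroxypropanoic acid F7. F7 would be coupled with MeNH(OMe)·HCl using EDC·HCl, HOBt and i-Pr2NEt in CH2Cl2, under conditions that never form a metal aldolate.

## Further compounds

F1 | step 6 | ethyl (3R)-3-(3,4-dimethoxyphenyl)-3-hydroxypropanoate | COc1ccc([C@H](O)CC(=O)OCC)cc1OC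
F2 | step 6 | (3R)-3-(3,4-dimethoxyphenyl)-3-hydroxy-N-methoxy-N-methylpropanamide | COc1ccc([C@H](O)CC(=O)N(C)OC)cc1OC
F3 | step 6 | (3S)-3-(3,4-dimethoxyphenyl)-3-[2-iodo-3,4,5-trimethoxy-6-(4,4,5,5-tetramethyl-1,3,2-dioxaborolan-2-yl)phenoxy]-N-methoxy-N-methylpropanamide | COc1ccc([C@@H](Oc2c(I)c(OC)c(OC)c(OC)c2B3OC(C)(C)C(C)(C)O3)CC(=O)N(C)OC)cc1OC
F4 | step 2 | 1,3-diiodo-4,5,6-trimethoxy-2-(methoxymethoxy)benzene | COCOc1c(I)c(OC)c(OC)c(OC)c1I
F5 | step 2 | 2-[3-iodo-4,5,6-trimethoxy-2-(methoxymethoxy)phenyl]-4,4,5,5-tetramethyl-1,3,2-dioxaborolane | COCOc1c(I)c(OC)c(OC)c(OC)c1B2OC(C)(C)C(C)(C)O2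
F6 | step 7 | (2S)-2-(3,4-dimethoxyphenyl)-5,6,7-trimethoxy-8-[(4,4,5,5-tetramethyl-1,3,2-dioxaborolan-2-yl)oxy]chroman-4-one | COc1ccc([C@@H]2CC(=O)c3c(c(OB4OC(C)(C)C(C)(C)O4)c(OC)c(OC)c3OC)O2)cc1OC
F7 | step 5 | (3S)-3-(3,4-dimethoxyphenyl)-3-hydroxypropanoic acid | COc1ccc([C@@H](O)CC(=O)O)cc1OC
A1 | alternative 1 | (2S)-8-(benzyloxy)-2-(3,4-dimethoxyphenyl)-5,6,7-trimethoxyspiro[chromane-4,2'-[1,3]dithiane] | COc1ccc([C@@H]2CC3(SCCCS3)c3c(c(OCc4ccccc4)c(OC)c(OC)c3OC)O2)cc1OC
A2 | alternative 1 | (3S)-3-[2-(benzyloxy)-6-(1,3-dithian-2-yl)-3,4,5-trimethoxyphenoxy]-3-(3,4-dimethoxyphenyl)propyl 4-methylbenzenesulfonate | COc1ccc([C@@H](Oc2c(C3SCCCS3)c(OC)c(OC)c(OC)c2OCc2ccccc2)CCOS(=O)(=O)c2ccc(C)cc2)cc1OC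
A3 | alternative 2 | (2S)-2,4-cis-4-(tert-butyldimethylsilyloxy)-2-(3,4-dimethoxyphenyl)-5,6,7-trimethoxychroman-8-ol | COc1ccc([C@@H]2C[C@H](O[Si](C)(C)C(C)(C)C)c3c(c(O)c(OC)c(OC)c3OC)O2)cc1OC
A4 | alternative 2 | 4-[(2S)-2,4-cis-4-(tert-butyldimethylsilyloxy)-2-(3,4-dimethoxyphenyl)-3,4-dihydro-2H-pyran-5-yl]-2,3,4-trimethoxycyclobut-2-en-1-one (ring carbon C4 of the cyclobutenone not defined) | COc1ccc([C@@H]2C[C@H](O[Si](C)(C)C(C)(C)C)C(C3(OC)C(OC)=C(OC)C3=O)=CO2)cc1OC
A5 | alternative 3 | (2S)-8-(tert-butyldimethylsilyloxy)-2-(3,4-dimethoxyphenyl)-5,6,7-trimethoxychroman-4-one | COc1ccc([C@@H]2CC(=O)c3c(c(O[Si](C)(C)C(C)(C)C)c(OC)c(OC)c3OC)O2)cc1OC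
A6 | alternative 3 | 1-[3-(tert-butyldimethylsilyloxy)-2-(3,4-dimethoxybenzyloxy)-4,5,6-trimethoxyphenyl]-2-diazoethan-1-one | COc1ccc(COc2c(C(=O)C=[N+]=[N-])c(OC)c(OC)c(OC)c2O[Si](C)(C)C(C)(C)C)cc1OC
A7 | alternative 3 | 7-(tert-butyldimethylsilyloxy)-2-(3,4-dimethoxybenzyl)-4,5,6-trimethoxybenzofuran-3(2H)-one (C2 not defined) | COc1ccc(CC2Oc3c(C2=O)c(OC)c(OC)c(OC)c3O[Si](C)(C)C(C)(C)C)cc1OC
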